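Atom labels used throughout: chromene O1, C2, C3, C4, C4a, C5–C8, C8a (benzene = ring A, pyran = ring B); bridge carbons Ca (on C1') and Cb (on C2); cyclohexene (ring C) C1' (quaternary), C2' (CHMe), C3'(Me)=C4'H, C5'H2, C6'H2. The target is (2R)-6,7,8-trimethoxy-2-methyl-2-{2-[(1S,2S)-1,2,3-trimethylcyclohex-3-en-1-yl]ethyl}-2H-chromen-5-ol.

## The problem

1. Ring A is fully substituted: five contiguous oxygens on C5–C8a, of which only O5 is a free phenol, plus carbon C4a. No simple building block carries this pattern with that one oxygen singled out.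
2. C2 is a tetrasubstituted allylic, benzylic ether carbon. Any step that ionises C2–O1 or opens ring B to an ortho-quinone methide (the usual oxa-6π chromene synthesis) destroys its configuration.
3. C2 (R) and C1' (S) are joined by two methylenes and are both fully substituted. Neither can control the other, and the bridge cannot be made by substitution at Ca or Cb (both neopentyl-type).
4. C2' (S) sits next to C1', with its methyl cis to the C1' methyl. The two groups on C1' (CH3 and CH2CH2R) are sterically almost equal, so enolate alkylation or protonation next to C1' has no reliable facial bias; C2' must be set by a stereospecific transfer.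
5. The trisubstituted C3'=C4' alkene must end up in one defined position beside C2'.
6. The electron-rich phenol (para-methoxyphenol, prone to quinone formation), the 2H-chromene (light, acid) and the ring C alkene (acid) will not survive rough late-stage treatment.
7. The feature that allows the key step: C5–C6–C7–C8, with the para-related O5–H / O8–Me pair flanking the two methoxy carbons, are the four carbons of dimethyl squarate, and C8a=C4a is the enol ether double bond of a 3,4-dihydro-2H-pyran (ring B) that already carries C2.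

## Retrosynthesis

**Target 25 from chromanol 23.** Only the C3=C4 unsaturation is removed. A 5-hydroxychroman is dehydrogenated through its ortho-quinone methide without touching C2–O1, so ring B can be carried saturated through the aromatic ring construction. The forward step must oxidise C4–H and nothing else.

**Chromanol 23 from cyclobutenone 20 (key disconnection), and 20 from dihydropyran 16 and dimethyl squarate 17.** Ring A is cut at C5–C4a (formed by 6π electrocyclisation) and C8–C8a (formed by addition of the C8a anion to a squarate carbonyl). Against forming the aryl ether bond O1–C8a or O1–C2, this cut never makes or breaks a bond at C2 or at oxygen. It also delivers the five-oxygen pattern already differentiated: the ketene oxygen becomes the free O5–H, and the oxygen methylated before heating becomes O8–Me. The precursor is a monocyclic enol ether plus a four-carbon commercial ring. The forward reaction must open the cyclobutenone with the alkenyl group turning inward and close onto C4a.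

**Dihydropyran 16 from mixed acetal 15.** The C5=C6 enol ether of ring B is added back by loss of methanol. Keeping it masked as the 2-methoxyoxane until the end lets the oxidative and Lewis-acidic steps on ring C run without an enol ether present.

**Acetal 15 from picolinate 14, alcohol 13 and enone 12.** The C2'–CH3 bond is cut. The methyl is brought in by anti SN2' substitution, which moves the alkene to C3'=C4' at the same time. C2' is then set by 1,3-chirality transfer from the C4' carbinol, which a CBS reduction fixes under reagent control. This is preferred to methylating an enolate next to C1', where CH3 and CH2CH2R offer no facial distinction.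

**Enone 12 from alkene 10 and enol triflate 9.** The C4' oxygen is removed (allylic oxidation in the forward sense) and the C3'–CH3 bond is cut (cross-coupling of a regiodefined enol triflate). The forward steps must keep the alkene at C2'=C3' and oxidise the only ring allylic CH2.

**Enol triflate 9 from acetal 4 and 3-methylcyclohex-2-en-1-one 5.** The C1'–Ca bond is cut. A catalytic asymmetric conjugate addition of the alkylmetal made from the vinyl group of 4 creates the quaternary centre C1' and joins the two halves in one step. It also leaves a regiodefined enolate that is trapped as 9. This is the only convergent union that leaves both neopentyl bridge carbons untouched and lets C2 arrive ready-made.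

**Acetal 4 from lactol 2 and (S)-linalool 1.** C2 is bought. The vinyl group of 1 becomes the bridge Cb–Ca. The prenyl arm is cut back by ozonolysis and extended by one carbon to give C3–C6 of the oxane. The spatial arrangement at the carbinol carbon is never changed (S in 1 becomes R in 25 only through CIP priorities).

## Roads not taken

**Alternative 1:** Biomimetic chromenylation, the most obvious route. Cut O1–C2 and C4–C4a. 4,5,6-Trimethoxybenzene-1,3-diol A1 is condensed with the enal A2 (amine or diammonium salt, heat). Knoevenagel-type condensation gives the vinyl ortho-quinone methide A3, which closes by oxa-6π electrocyclisation. C2 is created in that electrocyclisation, four bonds from the nearest stereocentre and on a planar intermediate, so both C2 epimers must be expected. A1 is not a commercial pattern, and A2 still needs ring C plus an (E)-trisubstituted enal. The chosen plan buys C2 and never opens ring B.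

**Alternative 2:** Asymmetric O-allylation plus ring-closing metathesis. Cut O1–C2 and C3=C4. Phenol A4 and the (E)-allylic carbonate A5 give the branched tertiary aryl ether A6 with a palladium catalyst and a chiral ligand; the second-generation Grubbs catalyst then closes ring B. The nucleophilic oxygen of A4 is flanked by OMe and vinyl and must form a tertiary ether, so branched/linear ratio and enantioselectivity are both at risk. A4 is a hexasubstituted arene with five oxygens to differentiate. A5 needs a linear chain extension from the neopentyl C1'. The chosen plan makes ring A in one operation from 17 and takes the bridge from the vinyl group of 1.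

**Alternative 3:** Diels–Alder construction of ring C. Cut C1'–C6' and C2'–C3'. Tiglic aldehyde and the silyloxydiene A7 give adduct A8 with a chiral Lewis acid; the cis C1'/C2' methyls follow from the dienophile geometry. The aldehyde carbon of A8 is Ca, so the bridge would need a Ca–Cb or Cb–C2 bond. A nucleophile at Cb is a β-alkoxy organometallic (it eliminates), and the other way C2 would arise by addition to a methyl ketone without facial control, so C2 could no longer be bought. The enol ether of A8 also lies at C4'=C5', the wrong side for the C3'=C4' alkene. The conjugate addition of the chosen plan forms C1'–Ca and brings C2 along.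

Key step: step 11

Assumption: (S)-(+)-linalool of high enantiomeric purity is taken as a purchasable starting material; its optical purity fixes that of C2.

Remark: compounds 4 and 7–15 are carried as mixtures of epimers at the acetal carbon, which becomes sp2 in step 9.

## Route

Step 1
Reactants: 1 (S)-(+)-linalool
Product: 2 (5S)-5-ethenyl-5-methyloxolan-2-ol (lactol; both anomers)
Conditions: O3, CH2Cl2/MeOH, −78 °C (Sudan red end point); then Me2S, −78 °C → rt
Reagents that add atoms: ozone, [O-][O+]=O
Why: Chemoselective ozonolysis: the electron-rich trisubstituted 6,7-alkene is cleaved much faster than the monosubstituted vinyl group, and the 4-hydroxy aldehyde closes to the five-membered lactol; the carbinol carbon (future C2) is not touched.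

Step 2
Reactants: 2 (5S)-5-ethenyl-5-methyloxolan-2-ol
Product: 4 (2S)-2-ethenyl-6-methoxy-2-methyloxane (both C6 epimers), via enol ether 3 (not isolated)
Conditions: Ph3P(CH2OMe)Cl, KOt-Bu, THF, 0 °C → rt; then PPTS (cat.), CH2Cl2, 0 °C
Reagents that add atoms: (methoxymethyl)triphenylphosphonium chloride, COC[P+](c1ccccc1)(c1ccccc1)c1ccccc1.[Cl-]
Why: Wittig methoxymethylenation of the lactol (through its hydroxy-aldehyde form) adds the one carbon ring B lacks, and acid-catalysed intramolecular acetalisation of the enol ether by the tertiary hydroxyl gives the six-membered mixed acetal, a masked dihydropyran that tolerates the organometallic and oxidative steps ahead.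

Step 3
Reactants: 4 (2S)-2-ethenyl-6-methoxy-2-methyloxane, 5 3-methylcyclohex-2-en-1-one
Product: 9 (3S)-3-{2-[(2S)-6-methoxy-2-methyloxan-2-yl]ethyl}-3-methylcyclohex-1-en-1-yl trifluoromethanesulfonate, via alkylzirconocene 6 (not isolated), via silyl enol ether 7 (not isolated), via lithium enolate 8 (not isolated)
Conditions: Cp2Zr(H)Cl, CH2Cl2, rt; then 5, (CuOTf)2·C6H6 (cat.), chiral phosphoramidite ligand (cat., enantiomer giving the 3S product), Me3SiCl, Et2O, rt; filtration (pentane); then MeLi, THF, 0 °C; then PhNTf2, −78 °C → rt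
Reagents that add atoms: N-phenylbis(trifluoromethanesulfonimide), O=S(=O)(N(c1ccccc1)S(=O)(=O)C(F)(F)F)C(F)(F)F
Why: Hydrozirconation puts zirconium on the terminal vinyl carbon; copper-catalysed asymmetric conjugate addition of the alkylzirconocene to the β-methyl enone forms C1'–Ca and sets the quaternary centre C1' under ligand control (C2, five bonds away, is a spectator). Me3SiCl captures the enolate as the regiodefined silyl enol ether, and MeLi/PhNTf2 turn it into the enol triflate without loss of regiochemistry.

Step 4
Reactants: 9 (3S)-3-{2-[(2S)-6-methoxy-2-methyloxan-2-yl]ethyl}-3-methylcyclohex-1-en-1-yl trifluoromethanesulfonate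
Product: 10 (2S)-2-{2-[(1S)-1,3-dimethylcyclohex-2-en-1-yl]ethyl}-6-methoxy-2-methyloxane
Conditions: MeMgBr, Fe(acac)3 (5 mol %), THF/NMP, −30 → 0 °C
Reagents that add atoms: methylmagnesium bromide, C[Mg]Br
Why: Iron-catalysed Kumada-type cross-coupling of an alkenyl triflate with a methyl Grignard reagent installs the C3' methyl and fixes the alkene at C2'=C3', the regiochemistry the allylic oxidation needs.

Step 5
Reactants: 10 (2S)-2-{2-[(1S)-1,3-dimethylcyclohex-2-en-1-yl]ethyl}-6-methoxy-2-methyloxane
Product: 12 (4R)-4-{2-[(2S)-6-methoxy-2-methyloxan-2-yl]ethyl}-2,4-dimethylcyclohex-2-en-1-one, via allylic alcohol mixture 11 (not isolated)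
Conditions: SeO2 (cat.), t-BuOOH (anhydrous, in decane), CH2Cl2, rt; then Dess–Martin periodinane, pyridine, CH2Cl2, 0 °C → rt
Reagents that add atoms: tert-butyl hydroperoxide, CC(C)(C)OO
Why: Riley-type allylic oxidation (ene reaction, then [2,3] shift) attacks the ring CH2 (C4') on the more substituted end of the alkene (CH2 is preferred over CH3, and C1' has no hydrogen); Dess–Martin oxidation converges both C4' epimers to the enone. The descriptor at C1' changes to R only through CIP priorities.

Step 6
Reactants: 12 (4R)-4-{2-[(2S)-6-methoxy-2-methyloxan-2-yl]ethyl}-2,4-dimethylcyclohex-2-en-1-one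
Product: 13 (1S,4S)-4-{2-[(2S)-6-methoxy-2-methyloxan-2-yl]ethyl}-2,4-dimethylcyclohex-2-en-1-ol
Conditions: (R)-2-methyl-CBS-oxazaborolidine (20 mol %), catecholborane, toluene, −78 °C
Reagents that add atoms: none
Why: CBS reduction: catalyst-controlled 1,2-hydride delivery, with the substituted alkenyl arm as the large group, sets the C4' carbinol as (S) (hydroxyl trans to the C1' methyl); the para-related C1' centre is too remote to interfere.

Step 7
Reactants: 13 (1S,4S)-4-{2-[(2S)-6-methoxy-2-methyloxan-2-yl]ethyl}-2,4-dimethylcyclohex-2-en-1-ol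
Product: 14 (1S,4S)-4-{2-[(2S)-6-methoxy-2-methyloxan-2-yl]ethyl}-2,4-dimethylcyclohex-2-en-1-yl pyridine-2-carboxylate
Conditions: pyridine-2-carboxylic acid, DCC, DMAP (cat.), CH2Cl2, rt
Reagents that add atoms: pyridine-2-carboxylic acid, OC(=O)c1ccccn1
Why: Steglich esterification with retention at C4'; the picolinate is a chelating leaving group that favours clean anti SN2' substitution.

Step 8
Reactants: 14 (1S,4S)-4-{2-[(2S)-6-methoxy-2-methyloxan-2-yl]ethyl}-2,4-dimethylcyclohex-2-en-1-yl pyridine-2-carboxylate
Product: 15 (2S)-6-methoxy-2-methyl-2-{2-[(1S,2S)-1,2,3-trimethylcyclohex-3-en-1-yl]ethyl}oxane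
Conditions: MeMgBr, CuBr·SMe2 (20 mol %), THF/Et2O, −40 → 0 °C
Reagents that add atoms: methylmagnesium bromide, C[Mg]Br
Why: Copper-catalysed allylic substitution of a picolinate by a methyl Grignard reagent takes the anti SN2' course: methyl enters C2' on the face opposite the C4'–O bond, cis to the C1' methyl and trans to the bridge, and the alkene moves to C3'=C4'. C2' is thus set by 1,3-chirality transfer from the reagent-controlled carbinol.

Step 9
Reactants: 15 (2S)-6-methoxy-2-methyl-2-{2-[(1S,2S)-1,2,3-trimethylcyclohex-3-en-1-yl]ethyl}oxane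
Product: 16 (2S)-2-methyl-2-{2-[(1S,2S)-1,2,3-trimethylcyclohex-3-en-1-yl]ethyl}-3,4-dihydro-2H-pyran
Conditions: Me3SiOTf, i-Pr2NEt, CH2Cl2, −20 °C → rt
Reagents that add atoms: none
Why: Silyl triflate/amine-mediated elimination of methanol from the mixed acetal (oxocarbenium ion, then deprotonation at the adjacent CH2) gives the cyclic enol ether; the ring C alkene and the three stereocentres are inert, and the acetal epimers converge.

Step 10
Reactants: 16 (2S)-2-methyl-2-{2-[(1S,2S)-1,2,3-trimethylcyclohex-3-en-1-yl]ethyl}-3,4-dihydro-2H-pyran, 17 dimethyl squarate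
Product: 20 2,3,4-trimethoxy-4-[(2S)-2-methyl-2-{2-[(1S,2S)-1,2,3-trimethylcyclohex-3-en-1-yl]ethyl}-3,4-dihydro-2H-pyran-6-yl]cyclobut-2-en-1-one (both C4 epimers), via lithiated dihydropyran 18 (not isolated), via lithium alkoxide 19 (not isolated)
Conditions: t-BuLi, THF, −78 → 0 °C; then 17, THF, −78 °C; then MeOTf, −78 °C → rt
Reagents that add atoms: methyl trifluoromethanesulfonate, COS(=O)(=O)C(F)(F)F
Why: α-Lithiation of the cyclic enol ether at C6, 1,2-addition of the alkenyllithium to one squarate carbonyl, and O-methylation of the tertiary alkoxide in the same flask. The oxygen methylated here becomes the C8 methyl ether, which is how the single free phenol is singled out; the new sp3 carbon is a transient stereocentre.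

Step 11
Reactants: 20 2,3,4-trimethoxy-4-[(2S)-2-methyl-2-{2-[(1S,2S)-1,2,3-trimethylcyclohex-3-en-1-yl]ethyl}-3,4-dihydro-2H-pyran-6-yl]cyclobut-2-en-1-one
Product: 23 (2R)-6,7,8-trimethoxy-2-methyl-2-{2-[(1S,2S)-1,2,3-trimethylcyclohex-3-en-1-yl]ethyl}-3,4-dihydro-2H-chromen-5-ol, via dienylketene 21 (not isolated), via cyclohexadienone 22 (not isolated)
Conditions: toluene (degassed), 110 °C, argon, exclusion of light
Reagents that add atoms: none
Why: Thermal conrotatory 4π electrocyclic opening of the cyclobutenone (C1–C4 bond) gives dienylketene 21; the C4 methoxy donor rotates outward, so the dihydropyranyl group turns inward, cis to the ketene. A disrotatory 6π electrocyclisation then bonds the ketene carbon to C5 of the dihydropyran (future C4a) and closes ring A as cyclohexa-2,4-dienone 22, which aromatises to phenol 23 by enolisation of the C4a hydrogen. The closest known reaction type is the Moore-type benzannulation of 4-alkenyl- or 4-aryl-4-alkoxycyclobutenones to 4-alkoxyphenols. No lasting stereocentre is made: C4 of 20 and C4a of 22 both become aromatic, and C2, C1' and C2' are spectators because no bond to them is made or broken. The selectivity needed is the placement of the free hydroxyl, and the mechanism fixes it: the ketene oxygen becomes O5–H, the pre-methylated oxygen becomes O8–Me, and the squarate methoxyls become O6 and O7. The electron-rich enol ether terminus should speed the closure; neutral, oxygen-free conditions protect the enol ether and the product phenol. The CIP descriptor at C2 changes to R once ring A is present; the geometry is unchanged.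

Step 12
Reactants: 23 (2R)-6,7,8-trimethoxy-2-methyl-2-{2-[(1S,2S)-1,2,3-trimethylcyclohex-3-en-1-yl]ethyl}-3,4-dihydro-2H-chromen-5-ol
Product: 25 (2R)-6,7,8-trimethoxy-2-methyl-2-{2-[(1S,2S)-1,2,3-trimethylcyclohex-3-en-1-yl]ethyl}-2H-chromen-5-ol, via quinone methide 24 (not isolated)
Conditions: DDQ (1.05 equiv), dry 1,4-dioxane, rt → 60 °C, exclusion of light
Reagents that add atoms: none
Why: DDQ dehydrogenation of an ortho-alkyl phenol: oxidation to the ortho-quinone methide (C5=O, C4a=C4) and a prototropic shift of a C3 hydrogen to oxygen give the 2H-chromene. Neither C2–O1 nor any bond to a stereocentre is broken, so C2 stays (R); the product is kept from light because 2H-chromenes ring-open photochemically.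

## Compound list

1 | (S)-(+)-linalool, (3S)-3,7-dimethylocta-1,6-dien-3-ol | O[C@](C)(C=C)CCC=C(C)C | starting material
2 | (5S)-5-ethenyl-5-methyloxolan-2-ol (both anomers) | O1[C@](C)(C=C)CCC1O | intermediate
3 | (3S)-7-methoxy-3-methylhepta-1,6-dien-3-ol (E/Z mixture) | O[C@](C)(C=C)CCC=COC | intermediate
4 | (2S)-2-ethenyl-6-methoxy-2-methyloxane (both C6 epimers) | O1[C@](C)(C=C)CCCC1OC | intermediate
5 | 3-methylcyclohex-2-en-1-one | CC1=CC(=O)CCC1 | starting material
6 | chlorobis(cyclopentadienyl){2-[(2S)-6-methoxy-2-methyloxan-2-yl]ethyl}zirconium | O1[C@](C)(CC[Zr](Cl)(C2C=CC=C2)C2C=CC=C2)CCCC1OC | intermediate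
7 | {[(3S)-3-{2-[(2S)-6-methoxy-2-methyloxan-2-yl]ethyl}-3-methylcyclohex-1-en-1-yl]oxy}trimethylsilane | O1[C@](C)(CC[C@]2(C)CCCC(O[Si](C)(C)C)=C2)CCCC1OC | intermediate
8 | lithium (3S)-3-{2-[(2S)-6-methoxy-2-methyloxan-2-yl]ethyl}-3-methylcyclohex-1-en-1-olate | O1[C@](C)(CC[C@]2(C)CCCC(O[Li])=C2)CCCC1OC | intermediate
9 | (3S)-3-{2-[(2S)-6-methoxy-2-methyloxan-2-yl]ethyl}-3-methylcyclohex-1-en-1-yl trifluoromethanesulfonate | O1[C@](C)(CC[C@]2(C)CCCC(OS(=O)(=O)C(F)(F)F)=C2)CCCC1OC | intermediate
10 | (2S)-2-{2-[(1S)-1,3-dimethylcyclohex-2-en-1-yl]ethyl}-6-methoxy-2-methyloxane | O1[C@](C)(CC[C@]2(C)CCCC(C)=C2)CCCC1OC | intermediate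
11 | (4S)-4-{2-[(2S)-6-methoxy-2-methyloxan-2-yl]ethyl}-2,4-dimethylcyclohex-2-en-1-ol (both C1 epimers) | O1[C@](C)(CC[C@]2(C)CCC(O)C(C)=C2)CCCC1OC | intermediate
12 | (4R)-4-{2-[(2S)-6-methoxy-2-methyloxan-2-yl]ethyl}-2,4-dimethylcyclohex-2-en-1-one | O1[C@](C)(CC[C@]2(C)CCC(=O)C(C)=C2)CCCC1OC | intermediate
13 | (1S,4S)-4-{2-[(2S)-6-methoxy-2-methyloxan-2-yl]ethyl}-2,4-dimethylcyclohex-2-en-1-ol | O1[C@](C)(CC[C@]2(C)CC[C@H](O)C(C)=C2)CCCC1OC | intermediate
14 | (1S,4S)-4-{2-[(2S)-6-methoxy-2-methyloxan-2-yl]ethyl}-2,4-dimethylcyclohex-2-en-1-yl pyridine-2-carboxylate | O1[C@](C)(CC[C@]2(C)CC[C@H](OC(=O)c3ccccn3)C(C)=C2)CCCC1OC | intermediate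
15 | (2S)-6-methoxy-2-methyl-2-{2-[(1S,2S)-1,2,3-trimethylcyclohex-3-en-1-yl]ethyl}oxane | O1[C@](C)(CC[C@]2(C)CCC=C(C)[C@H]2C)CCCC1OC | intermediate
16 | (2S)-2-methyl-2-{2-[(1S,2S)-1,2,3-trimethylcyclohex-3-en-1-yl]ethyl}-3,4-dihydro-2H-pyran | O1[C@](C)(CC[C@]2(C)CCC=C(C)[C@H]2C)CCC=C1 | intermediate
17 | dimethyl squarate, 3,4-dimethoxycyclobut-3-ene-1,2-dione | COC1=C(OC)C(=O)C1=O | starting material
18 | [(2S)-2-methyl-2-{2-[(1S,2S)-1,2,3-trimethylcyclohex-3-en-1-yl]ethyl}-3,4-dihydro-2H-pyran-6-yl]lithium | O1[C@](C)(CC[C@]2(C)CCC=C(C)[C@H]2C)CCC=C1[Li] | intermediate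
19 | lithium 2,3-dimethoxy-1-[(2S)-2-methyl-2-{2-[(1S,2S)-1,2,3-trimethylcyclohex-3-en-1-yl]ethyl}-3,4-dihydro-2H-pyran-6-yl]-4-oxocyclobut-2-en-1-olate | O1[C@](C)(CC[C@]2(C)CCC=C(C)[C@H]2C)CCC=C1C1(O[Li])C(OC)=C(OC)C1=O | intermediate
20 | 2,3,4-trimethoxy-4-[(2S)-2-methyl-2-{2-[(1S,2S)-1,2,3-trimethylcyclohex-3-en-1-yl]ethyl}-3,4-dihydro-2H-pyran-6-yl]cyclobut-2-en-1-one (both C4 epimers) | O1[C@](C)(CC[C@]2(C)CCC=C(C)[C@H]2C)CCC=C1C1(OC)C(OC)=C(OC)C1=O | intermediate
21 | (Z)-2,3,4-trimethoxy-4-[(2S)-2-methyl-2-{2-[(1S,2S)-1,2,3-trimethylcyclohex-3-en-1-yl]ethyl}-3,4-dihydro-2H-pyran-6-yl]buta-1,3-dien-1-one (dienylketene) | O1[C@](C)(CC[C@]2(C)CCC=C(C)[C@H]2C)CCC=C1/C(OC)=C(OC)\C(OC)=C=O | intermediate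
22 | 6,7,8-trimethoxy-2-methyl-2-{2-[(1S,2S)-1,2,3-trimethylcyclohex-3-en-1-yl]ethyl}-2,3,4,4a-tetrahydro-5H-chromen-5-one (cyclohexa-2,4-dienone) | O=C1C(OC)=C(OC)C(OC)=C2O[C@](C)(CC[C@]3(C)CCC=C(C)[C@H]3C)CCC12 | intermediate
23 | (2R)-6,7,8-trimethoxy-2-methyl-2-{2-[(1S,2S)-1,2,3-trimethylcyclohex-3-en-1-yl]ethyl}-3,4-dihydro-2H-chromen-5-ol | COc1c(O)c2c(c(OC)c1OC)O[C@](C)(CC[C@]1(C)CCC=C(C)[C@H]1C)CC2 | intermediate
24 | (2R)-6,7,8-trimethoxy-2-methyl-2-{2-[(1S,2S)-1,2,3-trimethylcyclohex-3-en-1-yl]ethyl}-2,3-dihydro-5H-chromen-5-one (ortho-quinone methide) | COC1=C(OC)C(OC)=C2O[C@](C)(CC[C@]3(C)CCC=C(C)[C@H]3C)CC=C2C1=O | intermediate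
25 | (2R)-6,7,8-trimethoxy-2-methyl-2-{2-[(1S,2S)-1,2,3-trimethylcyclohex-3-en-1-yl]ethyl}-2H-chromen-5-ol | COc1c(O)c2c(c(OC)c1OC)O[C@](C)(CC[C@]1(C)CCC=C(C)[C@H]1C)C=C2 | target

## Step count and risk

Total steps: 12. Longest linear sequence: 12 steps from 1 (5 and 17 are purchased).

**Step 11 (key step).** The tertiary methyl ether at C4 of 20 is doubly activated (allylic to the enol ether, on a strained ring). Ionisation or hydration of the enol ether at the temperature needed for ring opening, or partial inward rotation of the methoxy group, would divert the ketene away from the aromatic product. The fallback gives up the pre-set methyl ether and differentiates the oxygens after the annulation. It sets out from lithium alkoxide 19. Aqueous NH4Cl quench gives the free carbinol, 4-hydroxy-2,3-dimethoxy-4-(dihydropyranyl)cyclobut-2-en-1-one F1, which should open at lower temperature (toluene, about 100 °C, argon) in the classical hydroxy variant to the chroman-5,8-diol F2. One equivalent of MeI with K2CO3 in acetone should then methylate the more acidic and less hindered O8–H (flanked by two oxygen substituents, while O5–H is peri to C4H2), and the route is rejoined at 23.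

**Step 3.** The alkylzirconocene 6 carries an oxygen on the γ-carbon, so 1,3-elimination to a cyclopropane under silyl chloride activation may compete with transmetallation. The regiodefined silyl enol ether may be partly hydrolysed when carried on crude. Imperfect face selection would give the C1' epimer as a diastereomer. The fallback reverses the roles of methyl and chain and sets out from 4. Hydroboration with 9-borabicyclo[3.3.1]nonane gives the B-alkyl borane F3. Suzuki–Miyaura coupling with 3-iodocyclohex-2-en-1-one (PdCl2(dppf), Cs2CO3, DMF/THF/H2O) gives the 3-substituted cyclohexenone F4. Copper-catalysed asymmetric conjugate addition of MeMgBr (Cu(OTf)2, chiral N-heterocyclic carbene ligand, Et2O, 0 °C) gives the bromomagnesium enolate F5, which is triflated in the same flask with PhNTf2 to rejoin the route at 9.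

**Step 8.** C2' is neopentyl, so direct substitution at C4' (wrong regiochemistry) or a sluggish reaction may compete with attack at C2'. The fallback uses intramolecular delivery and sets out from enone 12. Reduction with the enantiomeric (S)-CBS catalyst gives the C4' epimer, (1R,4S)-allylic alcohol F6, and phenyl isocyanate gives its N-phenylcarbamate F7. N-Lithiation with MeLi, then CuI and a second equivalent of MeLi, delivers methyl from the carbamate-bound copper to C2' in the syn SN2' sense, on the same face as before, and the route is rejoined at 15.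

**Step 12.** The free para-methoxyphenol may be over-oxidised by DDQ (quinone formation with loss of the O8 methyl, or oxidative coupling) faster than the benzylic position is dehydrogenated. The fallback masks the phenol and sets out from 23. Acetylation (Ac2O, pyridine) gives the chromanyl acetate F8. DDQ in refluxing dioxane then abstracts hydride from the benzylic C4 of the deactivated ring to give the chromene acetate F9, and K2CO3 in methanol releases the phenol to rejoin at 25.

## Further compounds

F1 | step 11 | 4-hydroxy-2,3-dimethoxy-4-[(2S)-2-methyl-2-{2-[(1S,2S)-1,2,3-trimethylcyclohex-3-en-1-yl]ethyl}-3,4-dihydro-2H-pyran-6-yl]cyclobut-2-en-1-one | O1[C@](C)(CC[C@]2(C)CCC=C(C)[C@H]2C)CCC=C1C1(O)C(OC)=C(OC)C1=O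
F2 | step 11 | (2R)-6,7-dimethoxy-2-methyl-2-{2-[(1S,2S)-1,2,3-trimethylcyclohex-3-en-1-yl]ethyl}-3,4-dihydro-2H-chromene-5,8-diol | COc1c(O)c2c(c(O)c1OC)O[C@](C)(CC[C@]1(C)CCC=C(C)[C@H]1C)CC2
F3 | step 3 | 9-{2-[(2R)-6-methoxy-2-methyloxan-2-yl]ethyl}-9-borabicyclo[3.3.1]nonane | O1[C@](C)(CCB2C3CCCC2CCC3)CCCC1OC
F4 | step 3 | 3-{2-[(2S)-6-methoxy-2-methyloxan-2-yl]ethyl}cyclohex-2-en-1-one | O1[C@](C)(CCC2=CC(=O)CCC2)CCCC1OC
F5 | step 3 | bromomagnesium (3S)-3-{2-[(2S)-6-methoxy-2-methyloxan-2-yl]ethyl}-3-methylcyclohex-1-en-1-olate | O1[C@](C)(CC[C@]2(C)CCCC(O[Mg]Br)=C2)CCCC1OC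
F6 | step 8 | (1R,4S)-4-{2-[(2S)-6-methoxy-2-methyloxan-2-yl]ethyl}-2,4-dimethylcyclohex-2-en-1-ol | O1[C@](C)(CC[C@]2(C)CC[C@@H](O)C(C)=C2)CCCC1OC
F7 | step 8 | (1R,4S)-4-{2-[(2S)-6-methoxy-2-methyloxan-2-yl]ethyl}-2,4-dimethylcyclohex-2-en-1-yl N-phenylcarbamate | O1[C@](C)(CC[C@]2(C)CC[C@@H](OC(=O)Nc3ccccc3)C(C)=C2)CCCC1OC
F8 | step 12 | (2R)-6,7,8-trimethoxy-2-methyl-2-{2-[(1S,2S)-1,2,3-trimethylcyclohex-3-en-1-yl]ethyl}-3,4-dihydro-2H-chromen-5-yl acetate | COc1c(OC(C)=O)c2c(c(OC)c1OC)O[C@](C)(CC[C@]1(C)CCC=C(C)[C@H]1C)CC2
F9 | step 12 | (2R)-6,7,8-trimethoxy-2-methyl-2-{2-[(1S,2S)-1,2,3-trimethylcyclohex-3-en-1-yl]ethyl}-2H-chromen-5-yl acetate | COc1c(OC(C)=O)c2c(c(OC)c1OC)O[C@](C)(CC[C@]1(C)CCC=C(C)[C@H]1C)C=C2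
A1 | alternative 1 | 4,5,6-trimethoxybenzene-1,3-diol | Oc1cc(O)c(OC)c(OC)c1OC
A2 | alternative 1 | (2E)-3-methyl-5-[(1S,2S)-1,2,3-trimethylcyclohex-3-en-1-yl]pent-2-enal | O=C/C=C(\C)CC[C@]1(C)CCC=C(C)[C@H]1C
A3 | alternative 1 | vinyl ortho-quinone methide, 3-hydroxy-4,5,6-trimethoxy-2-{3-methyl-5-[(1S,2S)-1,2,3-trimethylcyclohex-3-en-1-yl]penta-1,3-dienylidene... written as 6-alkylidene-cyclohexa-2,4-dienone | O=C1C(=CC=C(C)CC[C@]2(C)CCC=C(C)[C@H]2C)C(O)=C(OC)C(OC)=C1OC
A4 | alternative 2 | 3-(benzyloxy)-2-ethenyl-4,5,6-trimethoxyphenol | Oc1c(OC)c(OC)c(OC)c(OCc2ccccc2)c1C=C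
A5 | alternative 2 | methyl (2E)-3-methyl-5-[(1S,2S)-1,2,3-trimethylcyclohex-3-en-1-yl]pent-2-en-1-yl carbonate | COC(=O)OC/C=C(\C)CC[C@]1(C)CCC=C(C)[C@H]1C
A6 | alternative 2 | 1-(benzyloxy)-2-ethenyl-4,5,6-trimethoxy-3-({(3R)-3-methyl-5-[(1S,2S)-1,2,3-trimethylcyclohex-3-en-1-yl]pent-1-en-3-yl}oxy)benzene | C=C[C@@](C)(CC[C@]1(C)CCC=C(C)[C@H]1C)Oc1c(OC)c(OC)c(OC)c(OCc2ccccc2)c1C=C
A7 | alternative 3 | tert-butyldimethyl[(3Z)-penta-1,3-dien-3-yloxy]silane | C=C/C(O[Si](C)(C)C(C)(C)C)=C/C
A8 | alternative 3 | (1R,2R)-4-[(tert-butyldimethylsilyl)oxy]-1,2,3-trimethylcyclohex-4-ene-1-carbaldehyde (C3 epimers) | O=C[C@]1(C)CC=C(O[Si](C)(C)C(C)(C)C)C(C)[C@H]1C
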